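Start with an easy step: count halvings of the electrophile instead of percentages, since on a logarithmic scale a first-order decay is a straight line. If each electrophile must meet a nucleophile and the nucleophile is in excess (pseudo-first-order), you can hold c_nucleophile at its charge. The electrophile then halves each time the product of c_nucleophile and time grows by a fixed amount.

| setting | winter | noon | autumn | east | north-east | north | south-west | south |
|---|---|---|---|---|---|---|---|---|
| electrophile | 2.9 mM | 15 mM | 13 mM | 13 mM | 13 mM | 20 mM | 4.0 mM | 25 mM |
| nucleophile | 3 equiv | 3 equiv | 3 equiv | 9.00 equiv | 3.00 equiv | 3.00 equiv | 3.00 equiv | 6.00 equiv |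
| free base | 2 equiv | 2 equiv | 2.2 equiv | 0.660 equiv | 2.00 equiv | 0.660 equiv | 2.00 equiv | 4.00 equiv |
| remark | run made earlier | run made earlier | run made earlier |  |  |  |  |  |
| time |  |  |  | 1.0 h | 1.0 h | 1.0 h | 1.0 h | 1.0 h |

| run | time / min | target / % |
|---|---|---|
| winter | 1.50 | 0 |
| winter | 5.00 | 0 |
| winter | 8.00 | 2 |
| winter | 12.0 | 2 |
| winter | 20.0 | 8 |
| winter | 25.0 | 8 |
| winter | 30.0 | 8 |
| noon | 1.50 | 0 |
| noon | 5.00 | 4 |
| noon | 8.00 | 11 |
| noon | 12.0 | 18 |
| noon | 20.0 | 24 |
| noon | 25.0 | 27 |
| noon | 30.0 | 33 |
| autumn | 2.50 | 0 |
| autumn | 5.00 | 8 |
| autumn | 8.00 | 8 |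
| autumn | 15.0 | 19 |
| autumn | 30.0 | 28 |

(standard deviation of a reading: 2 percentage points)



* the flasks put in order of amount of target, in percent of the electrophile charged, best first, at 1.0 h (east / north-east / north / south-west / south)
* the amount of target, in percent of the electrophile charged of the flask you put first, at 1.0 h
* the amount of target, in percent of the electrophile charged of the flask you put last, at 1.0 h

The noon run reached 33 % at 30.0 min, with c_nucleophile = 45.0 mM. Taken from that one reading, with its scatter of 2 percentage points, this gives

h = c_nucleophile · t · ln(2) / ln(1/(1 − y)) = 2340 mM·min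

I call h the halving dose: the product of c_nucleophile and time that halves the electrophile. A flask's half-time is h / c_nucleophile, and its count of halvings is n = c_nucleophile · t / h.

The winter run tests this, at 2.9 mM of electrophile against 15 mM in the noon run. It gets 0.112 halvings, so 7.45 % of target, and its reading is 8 %. The earlier runs held 2 equiv to 2.2 equiv of free base and 3 equiv of nucleophile, so they do not test either setting on its own. I leave the base out, and carrying h to 9.00 equiv of nucleophile in east is my assumption.

My ladder for 1.0 h, fastest first, gives half-time, halvings and target:

south: 15.6 min, 3.85, 93.1 %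

east: 20.0 min, 3.00, 87.5 %

north: 38.9 min, 1.54, 65.6 %

north-east: 59.9 min, 1.00, 50.1 %

south-west: 195 min, 0.308, 19.2 %

In south-west the half-time is longer than the hour, so my reckoning has that flask short of its first halving.

The forecast gives south > east > north > north-east > south-west, with 92 % first and 20 % last. It says “I assume the base is a stoichiometric acid scavenger”, and so holds east at 66 %. My ladder gives the same order but differs there, with 87.5 % for east.

The flasks give south > east > north > north-east > south-west, with 90.3 % in south and 19.8 % in south-west.

    nucleophile + acid set free ⇌ protonated nucleophile, settled at all times (K = 4000 M⁻¹)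
    acid set free + free base ⇌ salt of the base (K = 53600 M⁻¹, k = 0.0803 M⁻¹ s⁻¹)
    electrophile + nucleophile → acid set free + target (k = 0.00549 M⁻¹ s⁻¹)
    free base ⇌ dormant form (K = 0.317, k = 2.20 × 10⁻⁴ s⁻¹)
    electrophile + acid set free → side product (k = 0.0364 M⁻¹ s⁻¹)

East reaches 86.6 % of target, against the forecast's 66 %, from 0.660 equiv of free base; at 1.00 h it holds 11.2 mM of protonated nucleophile beside 0.0377 mM of salt of the base. South-west read at 4.0 h gets 1.23 halvings with the same halving dose, which reckons 42.6 % of the electrophile left. At that time that flask holds 46.1 % of the electrophile charged.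

All runs were generated by integration on assumed constants, noise included.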